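## Retrosynthetic overview

1. The strategy rests on C8a of ring A. It is ortho to C4a, the carbon that carries the C4 carbonyl, meta to the oxygens on C5 and C7, and next to the lavandulyl-bearing C8. A C8a–F bond is therefore an activated, position-specific stand-in for the O1–C8a bond.
2. The last disconnections are the four MOM ethers (mild acid) and then O1–C8a, by intramolecular SNAr of a 2-MOMO-1,3-diketone enolate. This closes ring C, the only ring made; rings A and B are bought.
3. In the diketone, C2–C3 comes from C-aroylation of an α-MOMO 2-fluoroaryl ketone enolate with the acyl imidazole of 4-(MOMO)benzoic acid. C4–C4a comes from an aryllithium and the MOM-glycolic Weinreb amide.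
4. C8–CH2 comes from Negishi coupling of a C8 aryl iodide with the zinc reagent from (R)-lavandulol, which supplies the only stereocentre.
5. For regiocontrol on 5-fluororesorcinol bis-MOM ether, silicon is placed first at C6, between the two OMOM groups. Both later metalations must then occur beside fluorine, and the silicon is removed with fluoride before the aroylation.

Key step: step 13

Assumption: (R)-lavandulol of high enantiomeric purity is taken as purchasable (otherwise by lipase resolution of the racemate). Its spatial arrangement is kept throughout, and the descriptor changes from R (CH2OH, CH2I, CH2Zn) to S (CH2Ar) only through CIP priorities.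

Convention: ring atoms carry flavone numbering (O1, C2–C4, C4a, C5–C8, C8a) from the first intermediate on. Lav = (2S)-5-methyl-2-(prop-1-en-2-yl)hex-4-en-1-yl. MOM = CH2OCH3.

## Route

**Step 1**
Reactants: 1 5-fluororesorcinol (5-fluorobenzene-1,3-diol)
Product: 2 1-fluoro-3,5-bis(methoxymethoxy)benzene
Conditions: MOMCl (2.5 equiv), i-Pr2NEt (3 equiv), CH2Cl2, 0 °C → rt
Reagents that add atoms: chloromethyl methyl ether, COCCl
Why: Amine-mediated O-alkylation of both phenols with the reactive α-chloro ether (Williamson-type MOM protection) should be straightforward, and MOM is chosen because it chelates lithium in the metalations, tolerates organometallics, fluoride and carbonate, and leaves under mild acid at the end.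

**Step 2**
Reactants: 2 1-fluoro-3,5-bis(methoxymethoxy)benzene
Product: 4 [4-fluoro-2,6-bis(methoxymethoxy)phenyl]trimethylsilane, via C6 aryllithium 3 (not isolated)
Conditions: n-BuLi (1.1 equiv), THF, −78 → −30 °C; TMSCl, −78 °C → rt
Reagents that add atoms: chlorotrimethylsilane, C[Si](C)(C)Cl
Why: Directed ortho-metalation with uncomplexed n-BuLi is governed by coordination, so the proton at the future C6, held between two chelating OMOM groups, should be removed ahead of those beside fluorine, and trapping with TMSCl parks a removable block on the only site that would otherwise compete in steps 3 and 8.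

**Step 3**
Reactants: 4 [4-fluoro-2,6-bis(methoxymethoxy)phenyl]trimethylsilane
Product: 6 [4-fluoro-3-iodo-2,6-bis(methoxymethoxy)phenyl]trimethylsilane, via C8 aryllithium 5 (not isolated)
Conditions: s-BuLi (1.1 equiv), TMEDA, THF, −78 °C; I2, THF, −78 °C → rt
Reagents that add atoms: iodine, II
Why: Directed ortho-metalation followed by iodinolysis should work because the two remaining ring protons are equivalent, each is acidified by an adjacent fluorine and an adjacent OMOM group, the 2-fluoroaryllithium does not lose LiF at −78 °C, and iodine turns it into the electrophile for the cross-coupling.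

**Step 4**
Reactants: 7 (R)-lavandulol [(2R)-5-methyl-2-(prop-1-en-2-yl)hex-4-en-1-ol]
Product: 8 (R)-lavandulyl iodide [(3R)-3-(iodomethyl)-2,6-dimethylhepta-1,5-diene]
Conditions: PPh3, imidazole, I2, CH2Cl2, 0 °C
Reagents that add atoms: iodine, II
Why: In this Appel reaction the alkoxyphosphonium salt is displaced by iodide in an SN2 process at the primary carbon, so the neighbouring stereocentre is not touched and the imidazole-buffered medium leaves both alkenes alone.

**Step 5**
Reactants: 8 (R)-lavandulyl iodide; 6 [4-fluoro-3-iodo-2,6-bis(methoxymethoxy)phenyl]trimethylsilane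
Product: 10 [4-fluoro-2,6-bis(methoxymethoxy)-3-Lav-phenyl]trimethylsilane, via lavandulylzinc iodide 9 (not isolated)
Conditions: 8, Zn dust (activated with BrCH2CH2Br, TMSCl), LiCl, THF, 30 °C; then 6, Pd(OAc)2 (3 mol %), SPhos (2-dicyclohexylphosphino-2′,6′-dimethoxybiphenyl, 6 mol %), THF, 25 → 45 °C
Reagents that add atoms: none
Why: In this Negishi coupling LiCl-assisted zinc insertion into the primary C–I bond gives a reagent whose stereocentre is β to the metal and so not at stake, and the bulky electron-rich biarylphosphine on palladium speeds oxidative addition to the doubly ortho-substituted iodide and reductive elimination ahead of β-hydride elimination, so the centre from (R)-lavandulol is carried over unchanged.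

**Step 6**
Reactants: 11 methyl glycolate
Product: 12 methyl 2-(methoxymethoxy)acetate
Conditions: MOMCl, i-Pr2NEt, CH2Cl2, 0 °C → rt
Reagents that add atoms: chloromethyl methyl ether, COCCl
Why: MOM protection of the primary alcohol by amine-mediated alkylation runs under conditions too mild for self-condensation of the ester.

**Step 7**
Reactants: 12 methyl 2-(methoxymethoxy)acetate
Product: 13 N-methoxy-2-(methoxymethoxy)-N-methylacetamide
Conditions: MeNH(OMe)·HCl (1.5 equiv), i-PrMgCl (3 equiv), THF, −20 → 0 °C; aq NH4Cl
Reagents that add atoms: N,O-dimethylhydroxylamine hydrochloride, CNOC.Cl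
Why: Aminolysis of the ester by the magnesium amide of N,O-dimethylhydroxylamine (Weinreb amide synthesis) is fast at low temperature, and the product amide is inert to the excess amide base.

**Step 8**
Reactants: 10 [4-fluoro-2,6-bis(methoxymethoxy)-3-Lav-phenyl]trimethylsilane; 13 N-methoxy-2-(methoxymethoxy)-N-methylacetamide
Product: 15 1-[2-fluoro-4,6-bis(methoxymethoxy)-3-Lav-5-(trimethylsilyl)phenyl]-2-(methoxymethoxy)ethan-1-one, via C4a aryllithium 14 (not isolated)
Conditions: s-BuLi (1.1 equiv), THF, −78 °C; 13, −78 °C; aq NH4Cl, −78 °C → rt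
Reagents that add atoms: none
Why: Directed ortho-metalation and Weinreb ketone synthesis should succeed because only one ring proton is left, it lies between F and OMOM and is kinetically far more acidic than the benzylic and allylic protons of the side chain, and the chelated tetrahedral adduct with 13 holds until the cold quench so that a single addition gives the ketone.

**Step 9**
Reactants: 15 silylated α-MOMO ketone
Product: 16 1-[2-fluoro-4,6-bis(methoxymethoxy)-3-Lav-phenyl]-2-(methoxymethoxy)ethan-1-one
Conditions: TBAF·3H2O, THF, 0 °C → rt
Reagents that add atoms: none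
Why: In this fluoride-induced protodesilylation, attack of fluoride on silicon releases an aryl anion equivalent at C6 that is stabilised by the two flanking acetal oxygens and protonated by the hydrate water, while MOM ethers, ketone, aryl fluoride and alkenes are inert to TBAF at room temperature.

**Step 10**
Reactants: 17 4-hydroxybenzoic acid
Product: 19 4-(methoxymethoxy)benzoic acid, via MOM ester 18 (not isolated)
Conditions: MOMCl (2.5 equiv), i-Pr2NEt (3 equiv), CH2Cl2, 0 °C → rt; concentrate; NaOH, MeOH/H2O, rt; 1 M HCl to pH 4, 0 °C
Reagents that add atoms: chloromethyl methyl ether, COCCl; sodium hydroxide, [Na+].[OH-]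
Why: Exhaustive MOM alkylation followed by saponification should work because hydroxide cleaves the methoxymethyl ester at the acyl carbon, whereas the aryl MOM ether is inert to base and to a brief cold acidification to pH 4.

**Step 11**
Reactants: 19 4-(methoxymethoxy)benzoic acid
Product: 20 1-[4-(methoxymethoxy)benzoyl]-1H-imidazole
Conditions: CDI (1.1 equiv), CH2Cl2, rt; quick cold-water wash
Reagents that add atoms: 1,1′-carbonyldiimidazole, O=C(n1ccnc1)n1ccnc1
Why: Carboxyl activation with CDI runs under neutral conditions with loss of CO2, which avoids the HCl that acid chloride formation would release onto the MOM ether, and it gives an acyl donor that favours C-acylation of lithium enolates.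

**Step 12**
Reactants: 16 α-MOMO 2-fluoroaryl ketone; 20 1-[4-(methoxymethoxy)benzoyl]-1H-imidazole
Product: 22 1-[2-fluoro-4,6-bis(methoxymethoxy)-3-Lav-phenyl]-2-(methoxymethoxy)-3-[4-(methoxymethoxy)phenyl]propane-1,3-dione (both labile C3 epimers), via lithium enolate 21 (not isolated)
Conditions: LiHMDS (2.2 equiv), THF, −78 °C; 20 (1.2 equiv), −78 → 0 °C; aq NH4Cl
Reagents that add atoms: none
Why: In this crossed Claisen-type C-acylation the chelated lithium enolate of the α-alkoxy ketone attacks the non-enolisable acyl imidazole at carbon, the second equivalent of base converts the more acidic diketone into its lithium chelate and so shields it from further reaction, and at or below 0 °C in THF this tight chelate should not yet displace fluoride.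

**Step 13**
Reactants: 22 2-MOMO-1,3-diketone
Product: 24 8-Lav-3,5,7-tris(methoxymethoxy)-2-[4-(methoxymethoxy)phenyl]-4H-chromen-4-one, via potassium enolate 23 (not isolated)
Conditions: K2CO3 (3 equiv, dried), DMF, 4 Å MS, 90 °C
Reagents that add atoms: none
Why: Carbonate removes the C3 proton, and in DMF the loosely paired potassium enolate 23 can turn about C3–C4 out of its chelated U-shape so that the oxygen on C2 faces C8a; it adds there to give a Meisenheimer anion with its charge on C4a, C6 and C8 and an outlet into the C4 carbonyl, O5 and O7 on uncharged carbons help only inductively, and expulsion of fluoride restores ring A. The closest known reaction type is the base-mediated intramolecular SNAr that turns 1-(2-fluoroaryl)-1,3-diketones into flavones and 2-fluorobenzoyl enaminones into 4-quinolones. Ring C closes as a six-membered ring by addition–elimination at sp2 C8a, formally 6-endo-trig with respect to the C4a=C8a bond, that is a vinylogous oxa-Michael addition followed by loss of fluoride. No stereocentre is created: the labile C3 centre of 22 becomes sp2 so both epimers converge, and the side-chain centre carries no proton that carbonate can remove. Oxygen versus carbon attack of the ambident enolate is settled by ring size (pyranone against a four-membered carbocycle), and the oxygen on C4 cannot reach ring A. Of the two positions ortho to the acyl group, C8a wins over C5 because fluorine lowers the barrier to addition and departs readily while the acetal oxide on C5 does neither, so O1 can only end up next to C8.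

**Step 14**
Reactants: 24 tetrakis-MOM ether
Product: 25 3,5,7-trihydroxy-2-(4-hydroxyphenyl)-8-[(2S)-5-methyl-2-(prop-1-en-2-yl)hex-4-en-1-yl]-4H-chromen-4-one (target)
Conditions: 3 M aq HCl/MeOH (1:10), 45 °C, stopped as soon as the last MOM group is gone
Reagents that add atoms: none
Why: Acid-catalysed acetal exchange with methanol removes the four MOM groups, those on O3 and O5 first, at an acidity too low to protonate the 1,1-disubstituted and trisubstituted alkenes, so cyclisation of the free O7–H onto the side chain should be avoided and the stereocentre is not involved.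

## Compound list

1 | 5-fluororesorcinol | Oc1cc(O)cc(F)c1 | starting material
2 | 1-fluoro-3,5-bis(methoxymethoxy)benzene | COCOc1cc(F)cc(OCOC)c1 | intermediate
3 | 4-fluoro-2,6-bis(methoxymethoxy)phenyllithium (C6 aryllithium) | [Li]c1c(OCOC)cc(F)cc1OCOC | intermediate
4 | [4-fluoro-2,6-bis(methoxymethoxy)phenyl]trimethylsilane | COCOc1cc(F)cc(OCOC)c1[Si](C)(C)C | intermediate
5 | 6-fluoro-2,4-bis(methoxymethoxy)-3-(trimethylsilyl)phenyllithium (C8 aryllithium) | [Li]c1c(F)cc(OCOC)c([Si](C)(C)C)c1OCOC | intermediate
6 | [4-fluoro-3-iodo-2,6-bis(methoxymethoxy)phenyl]trimethylsilane | COCOc1cc(F)c(I)c(OCOC)c1[Si](C)(C)C | intermediate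
7 | (R)-lavandulol | C=C(C)[C@@H](CC=C(C)C)CO | starting material
8 | (R)-lavandulyl iodide, (3R)-3-(iodomethyl)-2,6-dimethylhepta-1,5-diene | C=C(C)[C@@H](CC=C(C)C)CI | intermediate
9 | (R)-lavandulylzinc iodide | C=C(C)[C@@H](CC=C(C)C)C[Zn]I | intermediate
10 | [4-fluoro-2,6-bis(methoxymethoxy)-3-[(2S)-5-methyl-2-(prop-1-en-2-yl)hex-4-en-1-yl]phenyl]trimethylsilane | C=C(C)[C@@H](CC=C(C)C)Cc1c(OCOC)c([Si](C)(C)C)c(OCOC)cc1F | intermediate
11 | methyl glycolate | COC(=O)CO | starting material
12 | methyl 2-(methoxymethoxy)acetate | COCOCC(=O)OC | intermediate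
13 | N-methoxy-2-(methoxymethoxy)-N-methylacetamide | COCOCC(=O)N(C)OC | intermediate
14 | C4a aryllithium from 10 (Li between F and OMOM) | C=C(C)[C@@H](CC=C(C)C)Cc1c(OCOC)c([Si](C)(C)C)c(OCOC)c([Li])c1F | intermediate
15 | 1-[2-fluoro-4,6-bis(methoxymethoxy)-3-[(2S)-lavandulyl]-5-(trimethylsilyl)phenyl]-2-(methoxymethoxy)ethan-1-one | C=C(C)[C@@H](CC=C(C)C)Cc1c(OCOC)c([Si](C)(C)C)c(OCOC)c(C(=O)COCOC)c1F | intermediate
16 | 1-[2-fluoro-4,6-bis(methoxymethoxy)-3-[(2S)-lavandulyl]phenyl]-2-(methoxymethoxy)ethan-1-one | C=C(C)[C@@H](CC=C(C)C)Cc1c(OCOC)cc(OCOC)c(C(=O)COCOC)c1F | intermediate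
17 | 4-hydroxybenzoic acid | O=C(O)c1ccc(O)cc1 | starting material
18 | methoxymethyl 4-(methoxymethoxy)benzoate | COCOC(=O)c1ccc(OCOC)cc1 | intermediate
19 | 4-(methoxymethoxy)benzoic acid | COCOc1ccc(C(=O)O)cc1 | intermediate
20 | 1-[4-(methoxymethoxy)benzoyl]-1H-imidazole | COCOc1ccc(C(=O)n2ccnc2)cc1 | intermediate
21 | lithium enolate of 16 | C=C(C)[C@@H](CC=C(C)C)Cc1c(OCOC)cc(OCOC)c(C(O[Li])=COCOC)c1F | intermediate
22 | 1-[2-fluoro-4,6-bis(methoxymethoxy)-3-[(2S)-lavandulyl]phenyl]-2-(methoxymethoxy)-3-[4-(methoxymethoxy)phenyl]propane-1,3-dione (C3 labile, both epimers) | C=C(C)[C@@H](CC=C(C)C)Cc1c(OCOC)cc(OCOC)c(C(=O)C(OCOC)C(=O)c2ccc(OCOC)cc2)c1F | intermediate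
23 | potassium enolate of 22 | C=C(C)[C@@H](CC=C(C)C)Cc1c(OCOC)cc(OCOC)c(C(=O)C(OCOC)=C([O-])c2ccc(OCOC)cc2)c1F.[K+] | intermediate
24 | 8-[(2S)-lavandulyl]kaempferol 3,5,7,4′-tetrakis(methoxymethyl) ether | C=C(C)[C@@H](CC=C(C)C)Cc1c(OCOC)cc(OCOC)c2c(=O)c(OCOC)c(-c3ccc(OCOC)cc3)oc12 | intermediate
25 | 8-[(2S)-lavandulyl]kaempferol (CNP0185677.2) | C=C(C)[C@@H](CC=C(C)C)Cc1c(O)cc(O)c2c(=O)c(O)c(-c3ccc(O)cc3)oc12 | target

## Step count and risks

Total step count: 14.
Longest linear sequence: 9 steps from 5-fluororesorcinol (steps 1, 2, 3, 5, 8, 9, 12, 13, 14).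

**Step 13**

- **Risk:** The delocalised, cation-chelated diketonate may add too slowly to ring A. The activating carbonyl is itself part of the enolate and is twisted by two ortho substituents. Retro-Claisen cleavage by adventitious hydroxide could then overtake ring closure.
- **Fallback:** It sets out from 16 and brings O1 in from outside while the ketone is still a neutral activator.
  - Acetohydroxamic acid and K2CO3 in DMSO at 80 °C should displace fluoride to give the O-aryl acetohydroxamate F1.
  - This fragments in the flask by a Lossen rearrangement to the 2-hydroxyaryl ketone F2.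
  - O-acylation with 20 (DBU, CH2Cl2) gives the aryl ester F3.
  - Baker–Venkataraman rearrangement (KOt-Bu, THF) gives the 2-hydroxyaryl diketone F4.
  - HCl in MeOH then effects cyclodehydration through O1–C2 and removes the MOM groups in one operation.
  - The regiochemical marking by fluorine is kept, and the fallback comes back to the route at 25.

**Step 5**

- **Risk:** The homoallyl radical may rearrange (1,2-vinyl shift) during zinc insertion. Transmetalation and reductive elimination at the doubly ortho-substituted arylpalladium may be slow. That would open β-hydride elimination, alkene migration and erosion of the stereocentre.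
- **Fallback:** It reverses the polarity and sets out from 4 and 8.
  - Compound 4 is lithiated as in step 3 to 5.
  - Transmetalation with MgBr2·OEt2 at −78 °C gives the arylmagnesium bromide F5.
  - F5 is alkylated with 8 under Li2CuCl4 catalysis (THF/NMP, 0 °C → rt).
  - This is an SN2-type copper-catalysed coupling that involves neither an alkyl radical from metal insertion nor an alkylpalladium species. It comes back to the route at 10.

**Step 12**

- **Risk:** The hindered enolate may be acylated at oxygen. Proton transfer from product to enolate may stall the conversion. The amide base may consume the acyl donor.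
- **Fallback:** It sets out from 16.
  - The lithium enolate 21 is added at −78 °C to commercial 4-(methoxymethoxy)benzaldehyde and quenched cold to give the aldol adduct F6 as a mixture of diastereomers.
  - Dess–Martin periodinane with NaHCO3 in CH2Cl2 oxidises it to the diketone. The fallback comes back to the route at 22.

Further compounds
F1 | step 13 | N-[2-[(methoxymethoxy)acetyl]-3,5-bis(methoxymethoxy)-6-[(2S)-lavandulyl]phenoxy]acetamide (O-aryl acetohydroxamate) | C=C(C)[C@@H](CC=C(C)C)Cc1c(OCOC)cc(OCOC)c(C(=O)COCOC)c1ONC(C)=O
F2 | step 13 | 1-[2-hydroxy-4,6-bis(methoxymethoxy)-3-[(2S)-lavandulyl]phenyl]-2-(methoxymethoxy)ethan-1-one | C=C(C)[C@@H](CC=C(C)C)Cc1c(OCOC)cc(OCOC)c(C(=O)COCOC)c1O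
F3 | step 13 | 2-[(methoxymethoxy)acetyl]-3,5-bis(methoxymethoxy)-6-[(2S)-lavandulyl]phenyl 4-(methoxymethoxy)benzoate | C=C(C)[C@@H](CC=C(C)C)Cc1c(OCOC)cc(OCOC)c(C(=O)COCOC)c1OC(=O)c2ccc(OCOC)cc2
F4 | step 13 | 1-[2-hydroxy-4,6-bis(methoxymethoxy)-3-[(2S)-lavandulyl]phenyl]-2-(methoxymethoxy)-3-[4-(methoxymethoxy)phenyl]propane-1,3-dione | C=C(C)[C@@H](CC=C(C)C)Cc1c(OCOC)cc(OCOC)c(C(=O)C(OCOC)C(=O)c2ccc(OCOC)cc2)c1O
F5 | step 5 | [6-fluoro-2,4-bis(methoxymethoxy)-3-(trimethylsilyl)phenyl]magnesium bromide | Br[Mg]c1c(F)cc(OCOC)c([Si](C)(C)C)c1OCOC
F6 | step 12 | 1-[2-fluoro-4,6-bis(methoxymethoxy)-3-[(2S)-lavandulyl]phenyl]-3-hydroxy-2-(methoxymethoxy)-3-[4-(methoxymethoxy)phenyl]propan-1-one (mixture of diastereomers) | C=C(C)[C@@H](CC=C(C)C)Cc1c(OCOC)cc(OCOC)c(C(=O)C(OCOC)C(O)c2ccc(OCOC)cc2)c1F
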